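## Retrosynthetic overview

1. Feature: in the dihydrobenzofuran, C3 (the carbon bearing CH2OH) sits on C3a of ring B, ortho to the C7a–O1 oxygen. O1–C7a–C3a–C3 is therefore a masked ortho-quinone methide, and C2 with its guaiacyl ring C is a one-carbon benzylic ylide.
2. Last C–C bond: C5 of ring B to the CH2 on lactone C4, by Negishi coupling of a 5-bromodihydrobenzofuran with the zinc reagent of a (3R,4R)-3-benzyl-4-(iodomethyl)butyrolactone.
3. Key disconnection: C2–C3 and O1–C2, by [4+1] annulation. The methide is released from a racemic 2-(1-sulfonylalkyl)phenol and the benzylide is carried on twofold-symmetric (2S,5S)-2,5-dimethylthiolane.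
4. Lactone fragment: C4–vinyl by rhodium-catalysed asymmetric 1,4-addition to furan-2(5H)-one, C3–benzyl by trans-selective enolate alkylation, then the vinyl group is cut down to CH2I.
5. Ring order: the three arene rings and the lactone ring are bought. The dihydrofuran ring is the only ring formed.

Key step: step 11

Remark on the chemistry (thiolane antipode): the (2R,5R)-thiolanium benzylide is known to give (S,S)-diaryl epoxides with aldehydes, and the same open ylide face mapped on C2 (where aryl outranks C3 in the CIP order) means 2R, so the (2S,5S)-thiolane is assumed to lead to 2S,3R.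

Remark on the chemistry (protecting groups): the primary alcohol is carried as its tert-butyldiphenylsilyl (TBDPS) ether, which outlasts the acid of step 4, and both phenols end as tert-butyldimethylsilyl (TBS) ethers, so fluoride alone ends the synthesis and no hydrogenolysis comes near the benzylic C2–O1 bond.

## Route

Step 1
Reactants: 1 5-bromo-2-hydroxy-3-methoxybenzaldehyde
Product: 2 4-bromo-2-methoxy-6-vinylphenol
Conditions: MePPh3Br (2.5 equiv), KOtBu (2.5 equiv), THF, 0 °C to rt
Reagents that add atoms: methyltriphenylphosphonium bromide, C[P+](c1ccccc1)(c1ccccc1)c1ccccc1.[Br-]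
Why: Wittig methylenation, in which the extra base only parks the phenol as its potassium salt, as is routine for salicylaldehydes, and the aryl bromide is inert.

Step 2
Reactants: 2 4-bromo-2-methoxy-6-vinylphenol
Product: 3 rac-1-(5-bromo-2-hydroxy-3-methoxyphenyl)ethane-1,2-diol
Conditions: OsO4 (2 mol %), NMO (1.5 equiv), acetone/H2O 4:1, rt; aq Na2SO3
Reagents that add atoms: N-methylmorpholine N-oxide, C[N+]1([O-])CCOCC1; water, O
Why: Upjohn dihydroxylation of the terminal styrene, where the benzylic stereocentre is made racemic on purpose because step 11 erases it, and the para-blocked bromophenol should not be oxidised by NMO.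

Step 3
Reactants: 3 rac-1-(5-bromo-2-hydroxy-3-methoxyphenyl)ethane-1,2-diol
Product: 4 rac-4-bromo-2-[2-(tert-butyldiphenylsilyloxy)-1-hydroxyethyl]-6-methoxyphenol
Conditions: TBDPSCl (1.05 equiv), imidazole (2.2 equiv), CH2Cl2, 0 °C
Reagents that add atoms: tert-butyl(chloro)diphenylsilane, CC(C)(C)[Si](Cl)(c1ccccc1)c1ccccc1
Why: Sterically governed O-silylation, in which the bulky chlorosilane should take the primary alcohol ahead of the secondary benzylic alcohol and the 2,6-disubstituted, hydrogen-bonded phenol.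

Step 4
Reactants: 4 rac-4-bromo-2-[2-(tert-butyldiphenylsilyloxy)-1-hydroxyethyl]-6-methoxyphenol
Product: 5 rac-4-bromo-2-[2-(tert-butyldiphenylsilyloxy)-1-(p-toluenesulfonyl)ethyl]-6-methoxyphenol
Conditions: p-TolSO2H (2 equiv), 4 Å MS, CH2Cl2, rt to 35 °C
Reagents that add atoms: p-toluenesulfinic acid, Cc1ccc(S(=O)O)cc1
Why: Acid-promoted SN1-type substitution of an ortho-hydroxybenzylic alcohol by a sulfinic acid (the standard entry to 2-(1-sulfonylalkyl)phenols), in which the ortho-OH assists loss of water, S-attack gives the thermodynamically favoured sulfone, the TBDPS ether tolerates the weak acid and the stereocentre stays racemic.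

Step 5
Reactants: 6 (2R,5R)-hexane-2,5-diol
Product: 7 (2R,5R)-hexane-2,5-diyl dimethanesulfonate
Conditions: MsCl (2.4 equiv), Et3N (3 equiv), CH2Cl2, −20 to 0 °C
Reagents that add atoms: methanesulfonyl chloride, CS(=O)(=O)Cl
Why: O-Sulfonylation, which breaks no C–O bond and so leaves both stereocentres as they are.

Step 6
Reactants: 7 (2R,5R)-hexane-2,5-diyl dimethanesulfonate
Product: 8 (2S,5S)-2,5-dimethylthiolane
Conditions: Na2S·9H2O (1.1 equiv), EtOH, rt; pentane extraction, distillation
Reagents that add atoms: sodium sulfide, [Na+].[Na+].[S-2]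
Why: Double SN2 displacement by sulfide with five-membered ring closure, which inverts both centres and turns the (R,R)-dimesylate into the (S,S)-thiolane.

Step 7
Reactants: 9 vanillin
Product: 10 4-formyl-2-methoxyphenyl pivalate
Conditions: PivCl (1.1 equiv), Et3N (1.5 equiv), DMAP (5 mol %), CH2Cl2, 0 °C to rt
Reagents that add atoms: pivaloyl chloride, CC(C)(C)C(=O)Cl
Why: DMAP-catalysed O-acylation of the only nucleophilic group in the molecule.

Step 8
Reactants: 10 4-formyl-2-methoxyphenyl pivalate
Product: 11 4-(hydroxymethyl)-2-methoxyphenyl pivalate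
Conditions: NaBH4 (0.6 equiv), THF/MeOH 4:1, 0 °C
Reagents that add atoms: none
Why: Chemoselective borohydride reduction of the aldehyde, to which the hindered aryl ester is inert at 0 °C.

Step 9
Reactants: 11 4-(hydroxymethyl)-2-methoxyphenyl pivalate
Product: 12 4-(bromomethyl)-2-methoxyphenyl pivalate
Conditions: PBr3 (0.4 equiv), CH2Cl2, 0 °C
Reagents that add atoms: phosphorus tribromide, BrP(Br)Br
Why: Bromination of a benzylic alcohol through its phosphite ester (SN2), which the pivalate survives and which gives a bromide less prone to ionise than an alkoxy-substituted one.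

Step 10
Reactants: 8 (2S,5S)-2,5-dimethylthiolane; 12 4-(bromomethyl)-2-methoxyphenyl pivalate
Product: 13 (2S,5S)-2,5-dimethyl-1-(3-methoxy-4-pivaloyloxybenzyl)thiolanium tetrafluoroborate
Conditions: AgBF4 (1.05 equiv), CH2Cl2, 0 °C to rt, dark; filtration, precipitation with Et2O
Reagents that add atoms: silver tetrafluoroborate, [Ag+].F[B-](F)(F)F
Why: S-Alkylation of a hindered sulfide driven by silver-assisted halide abstraction, and because the thiolane is twofold-symmetric sulfur is not stereogenic and only one salt can form.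

Step 11
Reactants: 5 rac-4-bromo-2-[2-(tert-butyldiphenylsilyloxy)-1-(p-toluenesulfonyl)ethyl]-6-methoxyphenol; 13 (2S,5S)-2,5-dimethyl-1-(3-methoxy-4-pivaloyloxybenzyl)thiolanium tetrafluoroborate
Product: 17 (2S,3R)-5-bromo-3-[(tert-butyldiphenylsilyloxy)methyl]-7-methoxy-2-(3-methoxy-4-pivaloyloxyphenyl)-2,3-dihydrobenzofuran, via ortho-quinone methide 14 (not isolated), via benzylic sulfonium ylide 15 (not isolated), via phenoxide sulfonium betaine 16 (not isolated)
Conditions: 13 (1.5 equiv), Cs2CO3 (3.5 equiv), MeCN/CH2Cl2 1:1, −20 °C; 5 added over 3 h; then 0 °C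
Reagents that add atoms: none
Why: Proposed new method: Cs2CO3 deprotonates the phenol of 5, which expels p-toluenesulfinate to give the (E)-methide 14, and it also deprotonates the benzylic CH2 of 13 to the semi-stabilised ylide 15, whose carbon adds 1,4 to the exocyclic methide carbon (C2–C3 bond) in a step made irreversible by the re-aromatisation of ring B, giving betaine 16. The phenoxide of 16 then displaces the neutral thiolane at the benzylic carbon from the rear (O1–C2 bond), a 5-exo-tet SN2 closure of the dihydrofuran ring. The closest known reaction types are the carbonate-mediated [4+1] annulation of sulfonylphenol-derived ortho-quinone methides with carbonyl-stabilised sulfonium or ammonium ylides and the asymmetric benzylidene transfer from chiral thiolanium benzylides to aldehydes, and what is new is the union of an aryl-substituted chiral ylide with an ortho-quinone methide. C2 is controlled by the thiolane: in the favoured ylide conformer the aryl group points away from the ring, the methyl group syn to the ylide carbon shields one face, and attack through the open face of the (2S,5S)-ylide followed by inversion on closure should give 2S. C3 is controlled relative to C2 by the approach of the (E)-methide with its CH2OSi arm anti to the ylide aryl group (anti betaine), so the stereospecific closure should give the trans ring and hence 3R. The step needs ylide attack on the methide to outrun benzylation of sulfinate or phenoxide by 13, tautomerisation of 14 to a silyl enol ether and ionisation of 13, which the unhindered monosubstituted methide carbon, the slow addition of 5 to an excess of 13 and the electron-poor pivaloyloxy ring C should secure.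

Step 12
Reactants: 17 (2S,3R)-5-bromo-3-[(tert-butyldiphenylsilyloxy)methyl]-7-methoxy-2-(3-methoxy-4-pivaloyloxyphenyl)-2,3-dihydrobenzofuran
Product: 18 4-{(2S,3R)-5-bromo-3-[(tert-butyldiphenylsilyloxy)methyl]-7-methoxy-2,3-dihydrobenzofuran-2-yl}-2-methoxyphenol
Conditions: K2CO3 (1.5 equiv), MeOH/THF 2:1, rt; aq NH4Cl
Reagents that add atoms: none
Why: Base-mediated methanolysis (transesterification) of the activated aryl ester, done before any lactone is present, under conditions that leave the TBDPS ether, the aryl bromide and both stereocentres alone at room temperature.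

Step 13
Reactants: 18 4-{(2S,3R)-5-bromo-3-[(tert-butyldiphenylsilyloxy)methyl]-7-methoxy-2,3-dihydrobenzofuran-2-yl}-2-methoxyphenol
Product: 19 (2S,3R)-5-bromo-2-[4-(tert-butyldimethylsilyloxy)-3-methoxyphenyl]-3-[(tert-butyldiphenylsilyloxy)methyl]-7-methoxy-2,3-dihydrobenzofuran
Conditions: TBSCl (1.3 equiv), imidazole (2.5 equiv), DMF, rt
Reagents that add atoms: tert-butyl(chloro)dimethylsilane, CC(C)(C)[Si](C)(C)Cl
Why: Standard imidazole-promoted silylation of the only free OH, which removes the acidic proton that would quench the zinc reagent of step 21.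

Step 14
Reactants: 9 vanillin
Product: 20 4-(tert-butyldimethylsilyloxy)-3-methoxybenzaldehyde
Conditions: TBSCl (1.1 equiv), imidazole (2 equiv), CH2Cl2, rt
Reagents that add atoms: tert-butyl(chloro)dimethylsilane, CC(C)(C)[Si](C)(C)Cl
Why: Standard phenol silylation.

Step 15
Reactants: 20 4-(tert-butyldimethylsilyloxy)-3-methoxybenzaldehyde
Product: 21 [4-(tert-butyldimethylsilyloxy)-3-methoxyphenyl]methanol
Conditions: NaBH4 (0.6 equiv), MeOH, 0 °C
Reagents that add atoms: none
Why: Borohydride reduction of the aldehyde, which the aryl silyl ether survives during the short cold reaction.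

Step 16
Reactants: 21 [4-(tert-butyldimethylsilyloxy)-3-methoxyphenyl]methanol
Product: 22 4-(bromomethyl)-1-(tert-butyldimethylsilyloxy)-2-methoxybenzene
Conditions: PBr3 (0.4 equiv), Et2O, 0 °C; used at once
Reagents that add atoms: phosphorus tribromide, BrP(Br)Br
Why: Bromination of a benzylic alcohol through its phosphite ester, the labile electron-rich bromide being carried on without storage.

Step 17
Reactants: 23 furan-2(5H)-one
Product: 24 (S)-4-vinyldihydrofuran-2(3H)-one
Conditions: CH2=CHBF3K (2 equiv), [Rh(cod)2]BF4 (3 mol %), (S)-BINAP (3.3 mol %), toluene/H2O 20:1, 100 °C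
Reagents that add atoms: potassium vinyltrifluoroborate, C=C[B-](F)(F)F.[K+]
Why: Hayashi–Miyaura-type rhodium-catalysed asymmetric 1,4-addition of an alkenylboron reagent to an α,β-unsaturated lactone with protonation of the rhodium enolate by water, C4 being set by (S)-BINAP, which on cyclic enones and enoates directs the organorhodium to the face that here corresponds to the (S)-lactone.

Step 18
Reactants: 24 (S)-4-vinyldihydrofuran-2(3H)-one; 22 4-(bromomethyl)-1-(tert-butyldimethylsilyloxy)-2-methoxybenzene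
Product: 26 (3R,4R)-3-[4-(tert-butyldimethylsilyloxy)-3-methoxybenzyl]-4-vinyldihydrofuran-2(3H)-one, via lithium enolate 25 (not isolated)
Conditions: LiN(SiMe3)2 (1.05 equiv), THF, −78 °C; then 22 (1.1 equiv), −78 to −40 °C
Reagents that add atoms: none
Why: Lactone enolate alkylation, the classical last C–C bond of dibenzylbutyrolactone chemistry, in which C3 is set by substrate control because the bromide approaches enolate 25 on the face anti to the C4 vinyl group and gives the trans (3R,4R) lactone.

Step 19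
Reactants: 26 (3R,4R)-3-[4-(tert-butyldimethylsilyloxy)-3-methoxybenzyl]-4-vinyldihydrofuran-2(3H)-one
Product: 28 (3R,4S)-3-[4-(tert-butyldimethylsilyloxy)-3-methoxybenzyl]-4-(hydroxymethyl)dihydrofuran-2(3H)-one, via formyl lactone 27 (not isolated)
Conditions: O3, CH2Cl2/MeOH 4:1, −78 °C (Sudan Red 7B end-point); NaBH4 (3 equiv), −78 to 0 °C; AcOH
Reagents that add atoms: ozone, [O-][O+]=O
Why: Ozonolysis with reductive borohydride work-up, in which the dye end-point spares the arene, the cold reduction of 27 forestalls enolisation or β-elimination at C4, the spatial arrangement is kept (the descriptor changes to 4S by CIP ranking only), and any translactonisation would lead to the less stable cis isomer.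

Step 20
Reactants: 28 (3R,4S)-3-[4-(tert-butyldimethylsilyloxy)-3-methoxybenzyl]-4-(hydroxymethyl)dihydrofuran-2(3H)-one
Product: 29 (3R,4R)-3-[4-(tert-butyldimethylsilyloxy)-3-methoxybenzyl]-4-(iodomethyl)dihydrofuran-2(3H)-one
Conditions: I2 (1.3 equiv), PPh3 (1.3 equiv), imidazole (2.6 equiv), CH2Cl2, 0 °C to rt, dark
Reagents that add atoms: iodine, II
Why: Appel-type iodination of a primary alcohol under nearly neutral conditions, which touches no stereocentre (the descriptor returns to 4R by CIP ranking only).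

Step 21
Reactants: 29 (3R,4R)-3-[4-(tert-butyldimethylsilyloxy)-3-methoxybenzyl]-4-(iodomethyl)dihydrofuran-2(3H)-one; 19 (2S,3R)-5-bromo-2-[4-(tert-butyldimethylsilyloxy)-3-methoxyphenyl]-3-[(tert-butyldiphenylsilyloxy)methyl]-7-methoxy-2,3-dihydrobenzofuran
Product: 31 tris-O-silyl lappaol A (both phenols as TBS ethers, the primary alcohol as TBDPS ether), via alkylzinc iodide 30 (not isolated)
Conditions: 29 (1.4 equiv), Zn dust (activated with BrCH2CH2Br and Me3SiCl), LiCl, THF, 30 °C; then 19, Pd(OAc)2 (3 mol %), SPhos (6 mol %), THF, rt to 45 °C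
Reagents that add atoms: none
Why: Negishi sp3–sp2 cross-coupling, in which LiCl-promoted zinc insertion into the primary C–I bond gives 30, which has no β-leaving group (the acyloxy group sits γ to zinc) and tolerates lactone and silyl ethers, and the zerovalent palladium–SPhos catalyst formed from Pd(OAc)2 should couple it at the unhindered C5–Br of 19 faster than β-hydride elimination, with no stereocentre touched.

Step 22
Reactants: 31 tris-O-silyl lappaol A
Product: 32 lappaol A
Conditions: Bu4NF (4.5 equiv), AcOH (4.5 equiv), THF, 0 °C to rt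
Reagents that add atoms: none
Why: Fluoride-mediated cleavage of the three Si–O bonds, buffered by acetic acid so that lactone C3 does not epimerise and the para-hydroxybenzylic C2–O1 bond does not open by way of a para-quinone methide.

## Compound list

1 | 5-bromo-2-hydroxy-3-methoxybenzaldehyde | COc1cc(Br)cc(C=O)c1O | starting material
2 | 4-bromo-2-methoxy-6-vinylphenol | COc1cc(Br)cc(C=C)c1O | intermediate
3 | rac-1-(5-bromo-2-hydroxy-3-methoxyphenyl)ethane-1,2-diol | COc1cc(Br)cc(C(O)CO)c1O | intermediate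
4 | rac-4-bromo-2-[2-(tert-butyldiphenylsilyloxy)-1-hydroxyethyl]-6-methoxyphenol | COc1cc(Br)cc(C(O)CO[Si](c2ccccc2)(c2ccccc2)C(C)(C)C)c1O | intermediate
5 | rac-4-bromo-2-[2-(tert-butyldiphenylsilyloxy)-1-(p-toluenesulfonyl)ethyl]-6-methoxyphenol | COc1cc(Br)cc(C(CO[Si](c2ccccc2)(c2ccccc2)C(C)(C)C)S(=O)(=O)c2ccc(C)cc2)c1O | intermediate
6 | (2R,5R)-hexane-2,5-diol | C[C@@H](O)CC[C@@H](C)O | starting material
7 | (2R,5R)-hexane-2,5-diyl dimethanesulfonate | C[C@@H](OS(C)(=O)=O)CC[C@@H](C)OS(C)(=O)=O | intermediate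
8 | (2S,5S)-2,5-dimethylthiolane | C[C@H]1CC[C@H](C)S1 | intermediate
9 | vanillin | COc1cc(C=O)ccc1O | starting material
10 | 4-formyl-2-methoxyphenyl pivalate | COc1cc(C=O)ccc1OC(=O)C(C)(C)C | intermediate
11 | 4-(hydroxymethyl)-2-methoxyphenyl pivalate | COc1cc(CO)ccc1OC(=O)C(C)(C)C | intermediate
12 | 4-(bromomethyl)-2-methoxyphenyl pivalate | COc1cc(CBr)ccc1OC(=O)C(C)(C)C | intermediate
13 | (2S,5S)-2,5-dimethyl-1-(3-methoxy-4-pivaloyloxybenzyl)thiolanium tetrafluoroborate | C[C@H]1CC[C@H](C)[S+]1Cc1ccc(OC(=O)C(C)(C)C)c(OC)c1.F[B-](F)(F)F | intermediate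
14 | (6E)-4-bromo-6-[2-(tert-butyldiphenylsilyloxy)ethylidene]-2-methoxycyclohexa-2,4-dien-1-one (ortho-quinone methide) | CC(C)(C)[Si](c1ccccc1)(c1ccccc1)OC/C=C1\C=C(Br)C=C(OC)C1=O | intermediate
15 | [(2S,5S)-2,5-dimethylthiolan-1-ium-1-yl](3-methoxy-4-pivaloyloxyphenyl)methanide (ylide) | C[C@H]1CC[C@H](C)[S+]1[CH-]c1ccc(OC(=O)C(C)(C)C)c(OC)c1 | intermediate
16 | 4-bromo-2-{(1R,2R)-3-(tert-butyldiphenylsilyloxy)-1-[(2S,5S)-2,5-dimethylthiolan-1-ium-1-yl]-1-(3-methoxy-4-pivaloyloxyphenyl)propan-2-yl}-6-methoxyphenolate (anti betaine) | [O-]c1c(OC)cc(Br)cc1[C@H](CO[Si](c1ccccc1)(c1ccccc1)C(C)(C)C)[C@H](c1ccc(OC(=O)C(C)(C)C)c(OC)c1)[S+]1[C@@H](C)CC[C@@H]1C | intermediate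
17 | (2S,3R)-5-bromo-3-[(tert-butyldiphenylsilyloxy)methyl]-7-methoxy-2-(3-methoxy-4-pivaloyloxyphenyl)-2,3-dihydrobenzofuran | Brc1cc(OC)c2c(c1)[C@H](CO[Si](c1ccccc1)(c1ccccc1)C(C)(C)C)[C@@H](c1ccc(OC(=O)C(C)(C)C)c(OC)c1)O2 | intermediate
18 | 4-{(2S,3R)-5-bromo-3-[(tert-butyldiphenylsilyloxy)methyl]-7-methoxy-2,3-dihydrobenzofuran-2-yl}-2-methoxyphenol | Brc1cc(OC)c2c(c1)[C@H](CO[Si](c1ccccc1)(c1ccccc1)C(C)(C)C)[C@@H](c1ccc(O)c(OC)c1)O2 | intermediate
19 | (2S,3R)-5-bromo-2-[4-(tert-butyldimethylsilyloxy)-3-methoxyphenyl]-3-[(tert-butyldiphenylsilyloxy)methyl]-7-methoxy-2,3-dihydrobenzofuran | Brc1cc(OC)c2c(c1)[C@H](CO[Si](c1ccccc1)(c1ccccc1)C(C)(C)C)[C@@H](c1ccc(O[Si](C)(C)C(C)(C)C)c(OC)c1)O2 | intermediate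
20 | 4-(tert-butyldimethylsilyloxy)-3-methoxybenzaldehyde | COc1cc(C=O)ccc1O[Si](C)(C)C(C)(C)C | intermediate
21 | [4-(tert-butyldimethylsilyloxy)-3-methoxyphenyl]methanol | COc1cc(CO)ccc1O[Si](C)(C)C(C)(C)C | intermediate
22 | 4-(bromomethyl)-1-(tert-butyldimethylsilyloxy)-2-methoxybenzene | COc1cc(CBr)ccc1O[Si](C)(C)C(C)(C)C | intermediate
23 | furan-2(5H)-one | O=C1C=CCO1 | starting material
24 | (S)-4-vinyldihydrofuran-2(3H)-one | C1C(=O)OC[C@@H]1C=C | intermediate
25 | lithium enolate of 24 | C1=C([O-])OC[C@@H]1C=C.[Li+] | intermediate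
26 | (3R,4R)-3-[4-(tert-butyldimethylsilyloxy)-3-methoxybenzyl]-4-vinyldihydrofuran-2(3H)-one | COc1cc(C[C@H]2C(=O)OC[C@@H]2C=C)ccc1O[Si](C)(C)C(C)(C)C | intermediate
27 | (3R,4R)-3-[4-(tert-butyldimethylsilyloxy)-3-methoxybenzyl]-4-formyldihydrofuran-2(3H)-one | COc1cc(C[C@H]2C(=O)OC[C@@H]2C=O)ccc1O[Si](C)(C)C(C)(C)C | intermediate
28 | (3R,4S)-3-[4-(tert-butyldimethylsilyloxy)-3-methoxybenzyl]-4-(hydroxymethyl)dihydrofuran-2(3H)-one | COc1cc(C[C@H]2C(=O)OC[C@@H]2CO)ccc1O[Si](C)(C)C(C)(C)C | intermediate
29 | (3R,4R)-3-[4-(tert-butyldimethylsilyloxy)-3-methoxybenzyl]-4-(iodomethyl)dihydrofuran-2(3H)-one | COc1cc(C[C@H]2C(=O)OC[C@@H]2CI)ccc1O[Si](C)(C)C(C)(C)C | intermediate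
30 | {(3R,4R)-4-[4-(tert-butyldimethylsilyloxy)-3-methoxybenzyl]-5-oxotetrahydrofuran-3-yl}methylzinc iodide | COc1cc(C[C@H]2C(=O)OC[C@@H]2C[Zn]I)ccc1O[Si](C)(C)C(C)(C)C | intermediate
31 | tris-O-silyl lappaol A (two aryl TBS ethers, one primary TBDPS ether) | COc1cc(C[C@H]2C(=O)OC[C@@H]2Cc2cc(OC)c3c(c2)[C@H](CO[Si](c2ccccc2)(c2ccccc2)C(C)(C)C)[C@@H](c2ccc(O[Si](C)(C)C(C)(C)C)c(OC)c2)O3)ccc1O[Si](C)(C)C(C)(C)C | intermediate
32 | lappaol A | COc1cc(C[C@H]2C(=O)OC[C@@H]2Cc2cc(OC)c3c(c2)[C@H](CO)[C@@H](c2ccc(O)c(OC)c2)O3)ccc1O | target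

## Step count

Total step count: 22.

Longest linear sequence: 9 steps (steps 7, 8, 9, 10, 11, 12, 13, 21, 22 from vanillin; equally steps 1, 2, 3, 4, 11, 12, 13, 21, 22 from 1).

## Steps most likely to fail

**1. Step 11.**
- What may go wrong:
  - The methide may tautomerise to a silyl enol ether before it is trapped.
  - The salt may be consumed by benzylating the released sulfinate or the phenoxide.
  - Proton exchange at the sulfonium-bearing carbon of the betaine, or an unselective relative approach of ylide and methide, may erode both the trans preference and the enantiomeric purity.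
- Fallback: known chemistry, an intramolecular carbenoid C–H insertion. It sets out from 1 and 12 and comes back at 18.
  - Phenol 1 is O-alkylated with 12 (K2CO3, DMF) to 5-bromo-3-methoxy-2-[(3-methoxy-4-pivaloyloxybenzyl)oxy]benzaldehyde F1.
  - Wittig methoxymethylenation (MeOCH2PPh3Cl, KOtBu) gives the methyl enol ether F2.
  - Pyridinium chlorochromate, [C5H5NH][CrO3Cl], oxidises it to the methyl arylacetate F3.
  - Diazo transfer (p-acetamidobenzenesulfonyl azide, DBU) gives the aryldiazoacetate F4.
  - The chiral dirhodium carboxylate Rh2(R-PTTL)4, or its antipode if that is the one setting 2S, inserts the carbenoid into the benzylic ether CH2. This closes the ring to the cis ester F5.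
  - NaOMe in MeOH epimerises C3 and removes the pivalate, giving the trans phenolic ester F6.
  - LiBH4 reduces it to the phenolic primary alcohol F7.
  - TBDPSCl and imidazole silylate the primary alcohol of F7 to give 18.

**2. Step 21.**
- What may go wrong:
  - Zinc insertion may be sluggish.
  - Adventitious acid may protonate the zinc reagent.
  - Oxidative addition to the electron-rich bromide may be slow.
  - β-Hydride elimination after transmetalation would waste both advanced fragments.
- Fallback: the polarity is reversed and the lactone is built on the arene. It sets out from 19 and 22 and comes back at 31.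
  - (R)-Epichlorohydrin and diethyl malonate (NaOEt, EtOH) give ethyl (1S,5R)-2-oxo-3-oxabicyclo[3.1.0]hexane-1-carboxylate F8.
  - Bromide 19 is lithiated (n-BuLi, THF, −78 °C) and transmetalated (MgBr2·OEt2, then CuI, 20 mol %). It then opens the doubly activated cyclopropane of F8 at its CH2 (homoconjugate addition) to the (4R)-4-arylmethyl-3-ethoxycarbonyl lactone F9.
  - Alkylation with 22 (K2CO3, acetone) gives the quaternary ester F10.
  - Krapcho de-ethoxycarbonylation (LiCl, wet DMSO, 130 °C) with thermodynamic protonation gives the trans lactone 31. Material that loses an aryl silyl group there goes into step 22 all the same.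

**3. Step 17.**
- What may go wrong:
  - The vinyl reagent may protodeboronate.
  - Turnover with the five-membered lactone may be low.
  - The double bond may migrate into conjugation.
  - Enantiofacial discrimination may be insufficient.
- Fallback: racemic addition and classical resolution. It sets out from 23 and comes back at 24.
  - Vinylmagnesium bromide with CuBr·SMe2 and Me3SiCl adds 1,4 to 23 to give rac-4-vinyldihydrofuran-2(3H)-one F11.
  - AlMe3-mediated aminolysis with (S)-1-phenylethylamine gives two diastereomeric hydroxy amides. They are separated by crystallisation or chromatography.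
  - The isomer (3S)-3-(hydroxymethyl)-N-[(1S)-1-phenylethyl]pent-4-enamide F12 is hydrolysed and relactonised (aq H2SO4, dioxane, reflux) to 24.

## Further compounds

F1 | step 11 | 5-bromo-3-methoxy-2-[(3-methoxy-4-pivaloyloxybenzyl)oxy]benzaldehyde | COc1cc(Br)cc(C=O)c1OCc1ccc(OC(=O)C(C)(C)C)c(OC)c1
F2 | step 11 | 4-{[4-bromo-2-methoxy-6-(2-methoxyvinyl)phenoxy]methyl}-2-methoxyphenyl pivalate (E/Z mixture) | COC=Cc1cc(Br)cc(OC)c1OCc1ccc(OC(=O)C(C)(C)C)c(OC)c1
F3 | step 11 | methyl 2-{5-bromo-3-methoxy-2-[(3-methoxy-4-pivaloyloxybenzyl)oxy]phenyl}acetate | COC(=O)Cc1cc(Br)cc(OC)c1OCc1ccc(OC(=O)C(C)(C)C)c(OC)c1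
F4 | step 11 | methyl 2-diazo-2-{5-bromo-3-methoxy-2-[(3-methoxy-4-pivaloyloxybenzyl)oxy]phenyl}acetate | COC(=O)C(=[N+]=[N-])c1cc(Br)cc(OC)c1OCc1ccc(OC(=O)C(C)(C)C)c(OC)c1
F5 | step 11 | methyl (2S,3R)-cis-5-bromo-7-methoxy-2-(3-methoxy-4-pivaloyloxyphenyl)-2,3-dihydrobenzofuran-3-carboxylate | Brc1cc(OC)c2c(c1)[C@@H](C(=O)OC)[C@@H](c1ccc(OC(=O)C(C)(C)C)c(OC)c1)O2
F6 | step 11 | methyl (2S,3S)-trans-5-bromo-2-(4-hydroxy-3-methoxyphenyl)-7-methoxy-2,3-dihydrobenzofuran-3-carboxylate | Brc1cc(OC)c2c(c1)[C@H](C(=O)OC)[C@@H](c1ccc(O)c(OC)c1)O2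
F7 | step 11 | 4-[(2S,3R)-5-bromo-3-(hydroxymethyl)-7-methoxy-2,3-dihydrobenzofuran-2-yl]-2-methoxyphenol | Brc1cc(OC)c2c(c1)[C@H](CO)[C@@H](c1ccc(O)c(OC)c1)O2
F8 | step 21 | ethyl (1S,5R)-2-oxo-3-oxabicyclo[3.1.0]hexane-1-carboxylate | CCOC(=O)[C@]12C[C@H]1COC2=O
F9 | step 21 | ethyl (4R)-4-(arylmethyl)-2-oxotetrahydrofuran-3-carboxylate, aryl = C5 of the bis-silylated dihydrobenzofuran of 19 (C3 epimers) | CCOC(=O)C1C(=O)OC[C@@H]1Cc1cc(OC)c2c(c1)[C@H](CO[Si](c1ccccc1)(c1ccccc1)C(C)(C)C)[C@@H](c1ccc(O[Si](C)(C)C(C)(C)C)c(OC)c1)O2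
F10 | step 21 | 3-[4-(tert-butyldimethylsilyloxy)-3-methoxybenzyl] derivative of F9 (quaternary C3, configuration lost on decarboxylation) | CCOC(=O)C1(Cc2ccc(O[Si](C)(C)C(C)(C)C)c(OC)c2)C(=O)OC[C@@H]1Cc1cc(OC)c2c(c1)[C@H](CO[Si](c1ccccc1)(c1ccccc1)C(C)(C)C)[C@@H](c1ccc(O[Si](C)(C)C(C)(C)C)c(OC)c1)O2
F11 | step 17 | rac-4-vinyldihydrofuran-2(3H)-one | C=CC1COC(=O)C1
F12 | step 17 | (3S)-3-(hydroxymethyl)-N-[(1S)-1-phenylethyl]pent-4-enamide | OC[C@@H](CC(=O)N[C@@H](C)c1ccccc1)C=C
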